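**Retrosynthetic overview**
1. Last step, three bonds in one flask (C7–aryl, C1–C2, C3=C4): an aryl Grignard reagent adds 1,4 to a monocyclic cyclopentenone, the enolate closes a Claisen ring onto a side-chain ester, and silanol is lost. The six-membered ring, and with it the seven-membered ring of the bicyclo[3.2.1]octane, forms in this one operation, and C7 and C1 are set.
2. The cyclopentenone comes from Saegusa desaturation of a ketone whose side chain is built by aldol addition of a methoxyacetate ester to a quaternary α-formyl ketone.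
3. The quaternary centre C5 comes from Tsuji–Trost allylation of a 2-(hydroxymethylene)cyclopentanone, anti to the C6 methyl.
4. C6 is the only catalyst-set centre: asymmetric copper hydride reduction of a commercial methylcyclopentenone, with formylation of the regiodefined enolate.
5. Ring order: five-membered ring A is bought; six-membered ring B and the seven-membered ring are closed together at the end.

Assumption: (R)-p-Tol-BINAP is taken as the ligand hand that gives the (3R) ketone in step 1 (otherwise its antipode is used); atom labels C1–C8 in the Why lines follow the bicyclo[3.2.1]octane numbering of the target.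

**Step 1**
Reactants: 1 3-methylcyclopent-2-en-1-one; 2 ethyl formate
Product: 5 (3R,Z)-2-(hydroxymethylene)-3-methylcyclopentan-1-one, via silyl enol ether 3 (not isolated), via lithium enolate 4 (not isolated)
Conditions: CuCl (5 mol %), NaOt-Bu (5 mol %), (R)-p-Tol-BINAP (5 mol %), Ph2SiH2 (1.0 equiv), toluene, 0 °C; then MeLi (1.0 equiv), THF, −78 °C; then 2, −78 to 0 °C; 1 M HCl
Reagents that add atoms: none
Why: Asymmetric copper hydride conjugate reduction (Stryker-type, Buchwald ligand system) sets C6 as (R) under ligand control and leaves the enolate regiospecifically on the methyl-bearing side, so that silicon–lithium exchange and Claisen formylation can only functionalise the future C5.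

**Step 2**
Reactants: 5 (3R,Z)-2-(hydroxymethylene)-3-methylcyclopentan-1-one; 6 allyl methyl carbonate
Product: 7 (1S,2R)-1-allyl-2-methyl-5-oxocyclopentane-1-carbaldehyde
Conditions: Pd(PPh3)4 (2 mol %), THF, 23 °C
Reagents that add atoms: none
Why: Tsuji–Trost allylation under neutral carbonate conditions C-allylates the soft β-keto aldehyde enolate, and the π-allylpalladium electrophile attacks the planar enolate anti to the neighbouring methyl group, which fixes the quaternary C5 with allyl trans and formyl cis to that methyl.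

**Step 3**
Reactants: 7 (1S,2R)-1-allyl-2-methyl-5-oxocyclopentane-1-carbaldehyde; 8 methyl methoxyacetate
Product: 11 methyl 3-[(1S,2R)-1-allyl-2-methyl-5-oxocyclopentyl]-3-[(tert-butyldimethylsilyl)oxy]-2-methoxypropanoate (epimer mixture at the two side-chain carbons), via ester enolate 9 (not isolated), via lithium aldolate 10 (not isolated)
Conditions: 8, LiN(i-Pr)2, THF, −78 °C; then 7, −78 °C; then TBSOTf, −78 to −40 °C
Reagents that add atoms: tert-butyldimethylsilyl trifluoromethanesulfonate CC(C)(C)[Si](C)(C)OS(=O)(=O)C(F)(F)F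
Why: Lithium ester enolate aldol addition is chemoselective for the non-enolisable aldehyde over the hindered ketone and the aldolate is silylated cold before retro-aldol or deformylation can start, while the two new stereocentres need no control because both carbons become sp2 in step 5.

**Step 4**
Reactants: 11 methyl 3-[(1S,2R)-1-allyl-2-methyl-5-oxocyclopentyl]-3-[(tert-butyldimethylsilyl)oxy]-2-methoxypropanoate
Product: 13 methyl 3-[(1S,2R)-1-allyl-2-methyl-5-oxocyclopent-3-en-1-yl]-3-[(tert-butyldimethylsilyl)oxy]-2-methoxypropanoate, via trimethylsilyl enol ether 12 (not isolated)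
Conditions: LiN(i-Pr)2, Me3SiCl, THF, −78 °C; then Pd(OAc)2 (1.05 equiv), MeCN, 23 °C
Reagents that add atoms: none
Why: Saegusa–Ito oxidation: the ketone has a single enolisable α-carbon (C1) that is more acidic than the ester α-hydrogen, so one silyl enol ether forms and its palladium enolate undergoes β-hydride elimination to the enone without touching the existing stereocentres.

**Step 5**
Reactants: 13 methyl 3-[(1S,2R)-1-allyl-2-methyl-5-oxocyclopent-3-en-1-yl]-3-[(tert-butyldimethylsilyl)oxy]-2-methoxypropanoate; 14 4-bromo-1,2-dimethoxybenzene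
Product: 18 kadsurenin D [(1S,5S,6R,7R)-5-allyl-7-(3,4-dimethoxyphenyl)-3-methoxy-6-methylbicyclo[3.2.1]oct-3-ene-2,8-dione], via aryl Grignard reagent 15 (not isolated), via magnesium enolate 16 (not isolated), via silyloxy diketone 17 (not isolated)
Conditions: 14 (1.1 equiv), Mg, THF, 40 °C; then CuBr·SMe2 (15 mol %), 13, THF, −78 to 23 °C; aq. NH4Cl
Reagents that add atoms: none
Why: Proposed new method: copper-catalysed 1,4-addition of the aryl Grignard reagent occurs anti to the adjacent methyl (sets C7), the magnesium enolate so formed can only reach the ester that the quaternary centre holds on the face opposite to the new aryl group and closes a 6-(enolendo)-exo-trig Claisen (Dieckmann-type) ring that sets C1 and creates the bridged diketone, and the liberated alkoxide then removes the only acidic hydrogen (C3–H) so that E1cB loss of silanolate gives the conjugated enol ether and makes the otherwise reversible Claisen step irreversible; the closest known reaction types are the tandem cuprate conjugate addition–Dieckmann cyclisation and the α,α′-annulation of cyclopentanones to bicyclo[3.2.1]octan-8-ones.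

**Compound list**
1 | 3-methylcyclopent-2-en-1-one | CC1=CC(=O)CC1 | starting material
2 | ethyl formate | CCOC=O | starting material
3 | {[(3R)-3-methylcyclopent-1-en-1-yl]oxy}diphenylsilane | C[C@@H]1CCC(O[SiH](c2ccccc2)c2ccccc2)=C1 | intermediate
4 | lithium (3R)-3-methylcyclopent-1-en-1-olate | C[C@@H]1CCC(O[Li])=C1 | intermediate
5 | (3R,Z)-2-(hydroxymethylene)-3-methylcyclopentan-1-one | O=C1CC[C@@H](C)/C1=C/O | intermediate
6 | allyl methyl carbonate | C=CCOC(=O)OC | starting material
7 | (1S,2R)-1-allyl-2-methyl-5-oxocyclopentane-1-carbaldehyde | C=CC[C@]1(C=O)C(=O)CC[C@H]1C | intermediate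
8 | methyl methoxyacetate | COCC(=O)OC | starting material
9 | lithium 1,2-dimethoxyethen-1-olate | COC=C(OC)O[Li] | intermediate
10 | lithium 1-[(1S,2R)-1-allyl-2-methyl-5-oxocyclopentyl]-2,3-dimethoxy-3-oxopropan-1-olate (epimer mixture in the side chain) | C=CC[C@]1(C(O[Li])C(OC)C(=O)OC)C(=O)CC[C@H]1C | intermediate
11 | methyl 3-[(1S,2R)-1-allyl-2-methyl-5-oxocyclopentyl]-3-[(tert-butyldimethylsilyl)oxy]-2-methoxypropanoate (epimer mixture in the side chain) | C=CC[C@]1(C(O[Si](C)(C)C(C)(C)C)C(OC)C(=O)OC)C(=O)CC[C@H]1C | intermediate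
12 | methyl 3-[(1S,2R)-1-allyl-2-methyl-5-[(trimethylsilyl)oxy]cyclopent-4-en-1-yl]-3-[(tert-butyldimethylsilyl)oxy]-2-methoxypropanoate | C=CC[C@]1(C(O[Si](C)(C)C(C)(C)C)C(OC)C(=O)OC)C(O[Si](C)(C)C)=CC[C@H]1C | intermediate
13 | methyl 3-[(1S,2R)-1-allyl-2-methyl-5-oxocyclopent-3-en-1-yl]-3-[(tert-butyldimethylsilyl)oxy]-2-methoxypropanoate | C=CC[C@]1(C(O[Si](C)(C)C(C)(C)C)C(OC)C(=O)OC)C(=O)C=C[C@H]1C | intermediate
14 | 4-bromo-1,2-dimethoxybenzene | COc1ccc(Br)cc1OC | starting material
15 | (3,4-dimethoxyphenyl)magnesium bromide | COc1ccc([Mg]Br)cc1OC | intermediate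
16 | bromomagnesium (3R,4R,5S)-5-allyl-5-{1-[(tert-butyldimethylsilyl)oxy]-2,3-dimethoxy-3-oxopropyl}-3-(3,4-dimethoxyphenyl)-4-methylcyclopent-1-en-1-olate | C=CC[C@]1(C(O[Si](C)(C)C(C)(C)C)C(OC)C(=O)OC)C(O[Mg]Br)=C[C@H](c2ccc(OC)c(OC)c2)[C@H]1C | intermediate
17 | (1S,5S,6R,7R)-5-allyl-4-[(tert-butyldimethylsilyl)oxy]-7-(3,4-dimethoxyphenyl)-3-methoxy-6-methylbicyclo[3.2.1]octane-2,8-dione (epimer mixture at C3 and C4) | C=CC[C@]12C(O[Si](C)(C)C(C)(C)C)C(OC)C(=O)[C@H](C1=O)[C@H](c1ccc(OC)c(OC)c1)[C@H]2C | intermediate
18 | kadsurenin D, (1S,5S,6R,7R)-5-allyl-7-(3,4-dimethoxyphenyl)-3-methoxy-6-methylbicyclo[3.2.1]oct-3-ene-2,8-dione | C=CC[C@]12C=C(OC)C(=O)[C@H](C1=O)[C@H](c1ccc(OC)c(OC)c1)[C@H]2C | target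

**Totals**
Total step count: 5. Longest linear sequence: 5 steps (1 → 5 → 7 → 11 → 13 → 18).

**Steps most likely to fail, with fallbacks**

Step 5 is an untested cascade. The Claisen closure gives a diketone that cannot enolise at C1 and is therefore reversible until the elimination occurs, the bridged diketone can be cleaved by alkoxide, and the enolate may equilibrate to the ester side. The fallback separates the events and makes the acylation irreversible. It sets out from 13 and 15: the conjugate addition (CuBr·SMe2, THF, −78 °C) is quenched cold with acetic acid to give the keto ester methyl 3-[(1S,2R,3S)-1-allyl-3-(3,4-dimethoxyphenyl)-2-methyl-5-oxocyclopentyl]-3-[(tert-butyldimethylsilyl)oxy]-2-methoxypropanoate F1. The methyl ester is cleaved with Me3SnOH (1,2-dichloroethane, 80 °C) to 3-[(1S,2R,3S)-1-allyl-3-(3,4-dimethoxyphenyl)-2-methyl-5-oxocyclopentyl]-3-[(tert-butyldimethylsilyl)oxy]-2-methoxypropanoic acid F2. Carbonyldiimidazole converts this into the acyl imidazolide 3-[(1S,2R,3S)-1-allyl-3-(3,4-dimethoxyphenyl)-2-methyl-5-oxocyclopentyl]-3-[(tert-butyldimethylsilyl)oxy]-1-(imidazol-1-yl)-2-methoxypropan-1-one F3. Soft enolisation (MgBr2·OEt2, i-Pr2NEt, CH2Cl2) then closes ring B by C-acylation with a non-nucleophilic leaving group. The fallback comes back to the route at 17, now isolated, which DBU in CH2Cl2 converts into 18.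

Step 2 may give O-allylation or only modest facial selectivity at the new quaternary centre. The fallback sets out from 5: O-allylation (allyl bromide, K2CO3, acetone) gives (3R)-2-[(allyloxy)methylene]-3-methylcyclopentan-1-one F4, and heating in toluene at 110 °C triggers a Claisen rearrangement that delivers the allyl group suprafacially to the face anti to the methyl group. It comes back to the route at 7.

Step 3 exposes a hindered α-formyl ketone to a basic aldolate, which can undergo retro-aldol cleavage or deformylation. The fallback sets out from 7 and 8: 8 is converted (LiN(i-Pr)2, Me3SiCl, THF, −78 °C) into the silyl ketene acetal [(1,2-dimethoxyethenyl)oxy]trimethylsilane F5. A Mukaiyama aldol addition to 7 (BF3·OEt2, CH2Cl2, −78 °C) gives methyl 3-[(1S,2R)-1-allyl-2-methyl-5-oxocyclopentyl]-3-hydroxy-2-methoxypropanoate F6 without a free alkoxide. Silylation (TBSOTf, 2,6-lutidine, CH2Cl2) comes back to the route at 11.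

**Further compounds**
F1 | step 5 | methyl 3-[(1S,2R,3S)-1-allyl-3-(3,4-dimethoxyphenyl)-2-methyl-5-oxocyclopentyl]-3-[(tert-butyldimethylsilyl)oxy]-2-methoxypropanoate | C=CC[C@]1(C(O[Si](C)(C)C(C)(C)C)C(OC)C(=O)OC)C(=O)C[C@H](c2ccc(OC)c(OC)c2)[C@H]1C
F2 | step 5 | 3-[(1S,2R,3S)-1-allyl-3-(3,4-dimethoxyphenyl)-2-methyl-5-oxocyclopentyl]-3-[(tert-butyldimethylsilyl)oxy]-2-methoxypropanoic acid | C=CC[C@]1(C(O[Si](C)(C)C(C)(C)C)C(OC)C(=O)O)C(=O)C[C@H](c2ccc(OC)c(OC)c2)[C@H]1C
F3 | step 5 | 3-[(1S,2R,3S)-1-allyl-3-(3,4-dimethoxyphenyl)-2-methyl-5-oxocyclopentyl]-3-[(tert-butyldimethylsilyl)oxy]-1-(imidazol-1-yl)-2-methoxypropan-1-one | C=CC[C@]1(C(O[Si](C)(C)C(C)(C)C)C(OC)C(=O)n2ccnc2)C(=O)C[C@H](c2ccc(OC)c(OC)c2)[C@H]1C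
F4 | step 2 | (3R)-2-[(allyloxy)methylene]-3-methylcyclopentan-1-one | O=C1CC[C@@H](C)C1=COCC=C
F5 | step 3 | [(1,2-dimethoxyethenyl)oxy]trimethylsilane | COC=C(OC)O[Si](C)(C)C
F6 | step 3 | methyl 3-[(1S,2R)-1-allyl-2-methyl-5-oxocyclopentyl]-3-hydroxy-2-methoxypropanoate | C=CC[C@]1(C(O)C(OC)C(=O)OC)C(=O)CC[C@H]1C
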